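Cuts: (a) the aliphatic ester between the ring A side-chain oxygen and the central butanoyl C=O; (b) in ring A, the aryl ester C–O bond and the C1–C6 ring bond; (c) in ring B, the benzylic CH2–C(=O) bond and the aryl ester O–CH bond.
Enabling feature: ring A is a 2,4-dihydroxy-6-alkylbenzoate, that is a folded 3,5,7-trioxo ester. Its C2 and C4 hydroxyls and C6 mark the three former ketones, and the C1 carboxyl is bound to the oxygen of a hindered secondary alcohol, so ester and arene can both come from one acylketene.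
Forward, ring A: a dioxinone is extended to a diketo-dioxinone, its acylketene is captured by benzyl (R)-3-hydroxybutanoate, and aldol aromatisation closes the ring; benzylation and desilylation then free the side-chain alcohol.
Forward, ring B: orsellinic acid is esterified with a pentenol whose alkene is the latent central carboxyl, its methyl group is extended by lateral lithiation and Weinreb acylation, and the alkene is cleaved to the acid.
A Steglich coupling joins the halves; desilylation and one hydrogenolysis finish the synthesis.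
Stereochemistry: all four centres are (R). Three come unchanged from methyl (R)-3-hydroxybutanoate and the fourth from (S)-pent-4-en-2-ol by Mitsunobu inversion; no step creates a lasting stereocentre.

Key step: step 6

Remark: 1,3-dicarbonyl compounds are drawn as keto tautomers although they are largely enolised. The transient carbinol centres of 12 and 22 form as mixtures and are drawn without configuration.

Step 1
Reactants: 1 2,2,6-trimethyl-4H-1,3-dioxin-4-one
Product: 3 2,2-dimethyl-6-(2-oxopropyl)-4H-1,3-dioxin-4-one, via lithium dienolate 2 (not isolated)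
Conditions: LiN(SiMe3)2, THF, −78 °C; AcCl, −78 °C; 1 M HCl
Reagents that add atoms: acetyl chloride, CC(=O)Cl
Why: Deprotonation of the C6 methyl group gives the extended dienolate 2, which the acid chloride acylates at its terminal carbon (vinylogous Claisen-type C-acylation), an excess of 2 taking up the more acidic proton of 3.

Step 2
Reactants: 4 methyl (R)-3-hydroxybutanoate
Product: 5 methyl (R)-3-[(tert-butyldimethylsilyl)oxy]butanoate
Conditions: TBSCl, imidazole, DMF, rt
Reagents that add atoms: tert-butyldimethylsilyl chloride, CC(C)(C)[Si](C)(C)Cl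
Why: Imidazole-promoted silylation of a secondary alcohol forms only an O–Si bond, so the (R) centre is untouched.

Step 3
Reactants: 5 methyl (R)-3-[(tert-butyldimethylsilyl)oxy]butanoate
Product: 6 (R)-3-[(tert-butyldimethylsilyl)oxy]-N-methoxy-N-methylbutanamide
Conditions: MeNH(OMe)·HCl, iPrMgCl, THF, −20 to 0 °C
Reagents that add atoms: N,O-dimethylhydroxylamine hydrochloride, Cl.CNOC
Why: In this Weinreb amidation by the chloromagnesium amide made in the flask, acyl substitution at low temperature outruns α-deprotonation, so the β-silyloxy group is not eliminated and the configuration is kept.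

Step 4
Reactants: 3 2,2-dimethyl-6-(2-oxopropyl)-4H-1,3-dioxin-4-one; 6 (R)-3-[(tert-butyldimethylsilyl)oxy]-N-methoxy-N-methylbutanamide
Product: 8 (R)-6-[6-(tert-butyldimethylsilyloxy)-2,4-dioxoheptyl]-2,2-dimethyl-4H-1,3-dioxin-4-one, via dilithium dianion 7 (not isolated)
Conditions: 3, LiN(iPr)2 (2.2 equiv), THF, −78 °C; 6, −78 to −20 °C; 1 M HCl, 0 °C
Reagents that add atoms: none
Why: In this β-dicarbonyl dianion acylation (Weinreb ketone synthesis) only the last-formed terminal carbanion of 7 attacks the amide, and the chelated adduct releases the ketone only on the acid quench, so neither over-addition nor proton exchange with the product can interfere.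

Step 5
Reactants: 4 methyl (R)-3-hydroxybutanoate
Product: 9 benzyl (R)-3-hydroxybutanoate
Conditions: BnOH, Ti(OiPr)4 (cat.), PhMe, 100 °C, MeOH distilled off
Reagents that add atoms: benzyl alcohol, OCc1ccccc1
Why: Titanate-catalysed transesterification runs under nearly neutral conditions at the acyl carbon only and is driven by removal of methanol, so the carbinol centre and the free hydroxyl are left alone.

Step 6
Reactants: 8 (R)-6-[6-(tert-butyldimethylsilyloxy)-2,4-dioxoheptyl]-2,2-dimethyl-4H-1,3-dioxin-4-one; 9 benzyl (R)-3-hydroxybutanoate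
Product: 13 benzyl (R)-3-[(2,4-dihydroxy-6-{(R)-2-[(tert-butyldimethylsilyl)oxy]propyl}benzoyl)oxy]butanoate, via acylketene 10 (not isolated), via triketo ester 11 (not isolated), via aldol adduct 12 (not isolated)
Conditions: 8, 9 (1.5 equiv), PhMe (concentrated), 110 °C; cool to rt, Et3N; then 0.5 M aq. HCl, 0 °C, brief
Reagents that add atoms: none
Why: At 110 °C the dioxinone ring of 8 loses acetone in a retro-[4+2] process to give acylketene 10, whose central carbon is attacked by the hydroxyl of 9 under neutral conditions to give triketo ester 11, so the crowded aryl ester C–O bond is in place before any 2,6-disubstituted benzoic acid would have to be activated. Triethylamine then enolises the methylene between the new ester and the first ketone (future C1), this carbon adds to the terminal ketone of the chain (future C6) to give carbinol 12, and dilute acid removes water while the two remaining ketones tautomerise to the C2 and C4 phenols of 13. The closest known reaction type is the thermolysis of diketo-dioxinones with alcohol capture, followed by base then acid aromatisation to resorcylate esters. Ring A closes by a 6-exo-trig aldol addition at the ketone (enolendo when the enolate is drawn through the ring ketone, enolexo when drawn through the ester, both allowed for a six-membered ring). No lasting stereocentre is made, since the two centres of 12 vanish on aromatisation, and the two (R) centres lie β to carbonyl groups where neither heat nor amine can epimerise them. Three selectivities are needed: external O–H capture over internal capture of the ketene by the enolised diketone, secured by an excess of 9 at high concentration; aldol closure over Claisen closure of the other inner methylene onto the ester, secured by the more electrophilic ketone, the poor secondary alkoxide leaving group and the weak base; and survival of the 3-aroyloxybutanoate and the chain oxygen, secured by avoiding strong base and by the silyl ether, which blocks lactonisation.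

Step 7
Reactants: 13 benzyl (R)-3-[(2,4-dihydroxy-6-{(R)-2-[(tert-butyldimethylsilyl)oxy]propyl}benzoyl)oxy]butanoate
Product: 14 benzyl (R)-3-[(2,4-bis(benzyloxy)-6-{(R)-2-[(tert-butyldimethylsilyl)oxy]propyl}benzoyl)oxy]butanoate
Conditions: BnBr, K2CO3, Bu4NI (cat.), acetone, 56 °C
Reagents that add atoms: benzyl bromide, BrCc1ccccc1
Why: In this Williamson etherification of both phenols, carbonate deprotonates ArOH (the chelated C2 hydroxyl included on heating) but is far too weak to enolise the esters, so the 3-aroyloxybutanoate should not eliminate.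

Step 8
Reactants: 14 benzyl (R)-3-[(2,4-bis(benzyloxy)-6-{(R)-2-[(tert-butyldimethylsilyl)oxy]propyl}benzoyl)oxy]butanoate
Product: 15 benzyl (R)-3-({2,4-bis(benzyloxy)-6-[(R)-2-hydroxypropyl]benzoyl}oxy)butanoate
Conditions: HF·pyridine, THF, 0 °C to rt
Reagents that add atoms: none
Why: Fluoride-driven Si–O cleavage in a weakly acidic medium avoids the alkoxide that a basic fluoride source would generate, and with it both lactonisation onto the aryl ester and crotonate formation.

Step 9
Reactants: 16 2,4-dihydroxy-6-methylbenzoic acid (orsellinic acid); 17 (S)-pent-4-en-2-ol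
Product: 18 (R)-pent-4-en-2-yl 2,4-dihydroxy-6-methylbenzoate
Conditions: PPh3, DIAD (1 equiv each), THF, 0 °C to rt
Reagents that add atoms: none
Why: Mitsunobu esterification forms the bond by SN2 attack of the carboxylate on the activated carbinol carbon, so the hindrance of the 2,6-disubstituted acid does not matter, the (S) alcohol gives the (R) ester by inversion, and with one equivalent of alcohol the far more acidic carboxyl reacts ahead of the phenols.

Step 10
Reactants: 18 (R)-pent-4-en-2-yl 2,4-dihydroxy-6-methylbenzoate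
Product: 19 (R)-pent-4-en-2-yl 2,4-bis(benzyloxy)-6-methylbenzoate
Conditions: BnBr, K2CO3, DMF, 60 °C
Reagents that add atoms: benzyl bromide, BrCc1ccccc1
Why: This is a Williamson etherification of both phenols on a substrate with no base-sensitive group.

Step 11
Reactants: 19 (R)-pent-4-en-2-yl 2,4-bis(benzyloxy)-6-methylbenzoate; 6 (R)-3-[(tert-butyldimethylsilyl)oxy]-N-methoxy-N-methylbutanamide
Product: 21 (R)-pent-4-en-2-yl 2,4-bis(benzyloxy)-6-{(R)-4-[(tert-butyldimethylsilyl)oxy]-2-oxopentyl}benzoate, via benzylic lithium 20 (not isolated)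
Conditions: LiN(iPr)2 (2 equiv), THF, −78 °C; 6, −78 °C; AcOH, −78 °C
Reagents that add atoms: none
Why: Lateral lithiation of the ortho-toluate gives the ester-stabilised anion 20, whose acylation by the Weinreb amide stops at the ketone, while the bulky secondary ester suppresses self-condensation and the cold acidic quench prevents enolate attack on the ester.

Step 12
Reactants: 21 (R)-pent-4-en-2-yl 2,4-bis(benzyloxy)-6-{(R)-4-[(tert-butyldimethylsilyl)oxy]-2-oxopentyl}benzoate
Product: 23 (R)-4-oxobutan-2-yl 2,4-bis(benzyloxy)-6-{(R)-4-[(tert-butyldimethylsilyl)oxy]-2-oxopentyl}benzoate, via vicinal diol 22 (not isolated)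
Conditions: OsO4 (cat.), NaIO4, 2,6-lutidine, dioxane–H2O, rt
Reagents that add atoms: osmium tetroxide, O=[Os](=O)(=O)=O; sodium periodate, [Na+].[O-]I(=O)(=O)=O
Why: Lemieux–Johnson oxidation dihydroxylates the only C=C bond and cleaves diol 22 in the same flask, leaving arene, ketone, silyl ether and benzyl ethers untouched.

Step 13
Reactants: 23 (R)-4-oxobutan-2-yl 2,4-bis(benzyloxy)-6-{(R)-4-[(tert-butyldimethylsilyl)oxy]-2-oxopentyl}benzoate
Product: 24 (R)-3-[(2,4-bis(benzyloxy)-6-{(R)-4-[(tert-butyldimethylsilyl)oxy]-2-oxopentyl}benzoyl)oxy]butanoic acid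
Conditions: NaClO2, NaH2PO4, 2-methyl-2-butene (excess), tBuOH–H2O, 0 °C to rt
Reagents that add atoms: sodium chlorite, [Na+].[O-]Cl=O
Why: Pinnick oxidation in a weakly acidic buffer takes the crude β-aroyloxy aldehyde to the acid without base-induced elimination, and the alkene scavenger keeps hypochlorous acid away from the electron-rich arene.

Step 14
Reactants: 15 benzyl (R)-3-({2,4-bis(benzyloxy)-6-[(R)-2-hydroxypropyl]benzoyl}oxy)butanoate; 24 (R)-3-[(2,4-bis(benzyloxy)-6-{(R)-4-[(tert-butyldimethylsilyl)oxy]-2-oxopentyl}benzoyl)oxy]butanoic acid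
Product: 25 fully protected hansforester I (four phenol benzyl ethers, benzyl ester, ring B side-chain TBS ether)
Conditions: DCC, DMAP (cat.), CH2Cl2, 0 °C to rt
Reagents that add atoms: none
Why: Steglich esterification of an unhindered aliphatic acid with a secondary alcohol forms the bond at the acyl carbon, so the carbinol centre of 15 is retained, and the low temperature with only catalytic DMAP limits β-elimination of the activated acid.

Step 15
Reactants: 25 fully protected hansforester I
Product: 26 hansforester I tetrabenzyl ether benzyl ester (free ring B side-chain hydroxyl)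
Conditions: HF·pyridine, THF, 0 °C to rt
Reagents that add atoms: none
Why: Fluoride-mediated Si–O cleavage in a weakly acidic medium frees the β-hydroxy ketone without the retro-aldol, dehydration or crotonate-forming elimination that a basic fluoride source would invite.

Step 16
Reactants: 26 hansforester I tetrabenzyl ether benzyl ester
Product: 27 hansforester I
Conditions: H2 (1 atm), Pd/C, EtOAc–EtOH, rt
Reagents that add atoms: none
Why: Heterogeneous hydrogenolysis cleaves the four aryl benzyl ethers and the benzyl ester in one neutral operation that leaves the three ester links, the ketone, the secondary alcohol and all four (R) centres untouched.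

Compound list
1 | 2,2,6-trimethyl-4H-1,3-dioxin-4-one | CC1=CC(=O)OC(C)(C)O1 | starting material
2 | lithium 2,2-dimethyl-6-methylidene-1,3-dioxin-4-olate (dienolate of 1) | [Li+].[O-]C1=CC(=C)OC(C)(C)O1 | intermediate
3 | 2,2-dimethyl-6-(2-oxopropyl)-4H-1,3-dioxin-4-one | CC(=O)CC1=CC(=O)OC(C)(C)O1 | intermediate
4 | methyl (R)-3-hydroxybutanoate | C[C@@H](O)CC(=O)OC | starting material
5 | methyl (R)-3-[(tert-butyldimethylsilyl)oxy]butanoate | C[C@H](CC(=O)OC)O[Si](C)(C)C(C)(C)C | intermediate
6 | (R)-3-[(tert-butyldimethylsilyl)oxy]-N-methoxy-N-methylbutanamide | C[C@H](CC(=O)N(C)OC)O[Si](C)(C)C(C)(C)C | intermediate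
7 | dilithium dianion of 3 | [Li+].[Li+].C=C([O-])C=C1C=C([O-])OC(C)(C)O1 | intermediate
8 | (R)-6-[6-(tert-butyldimethylsilyloxy)-2,4-dioxoheptyl]-2,2-dimethyl-4H-1,3-dioxin-4-one | C[C@H](CC(=O)CC(=O)CC1=CC(=O)OC(C)(C)O1)O[Si](C)(C)C(C)(C)C | intermediate
9 | benzyl (R)-3-hydroxybutanoate | C[C@@H](O)CC(=O)OCc1ccccc1 | intermediate
10 | (R)-9-[(tert-butyldimethylsilyl)oxy]-3,5,7-trioxodec-1-en-1-one (acylketene) | C[C@H](CC(=O)CC(=O)CC(=O)C=C=O)O[Si](C)(C)C(C)(C)C | intermediate
11 | (R)-4-(benzyloxy)-4-oxobutan-2-yl (R)-9-[(tert-butyldimethylsilyl)oxy]-3,5,7-trioxodecanoate (triketo ester) | C[C@H](CC(=O)CC(=O)CC(=O)CC(=O)O[C@H](C)CC(=O)OCc1ccccc1)O[Si](C)(C)C(C)(C)C | intermediate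
12 | aldol adduct: 2-hydroxy-4,6-dioxocyclohexanecarboxylate of 9 bearing the (R)-2-silyloxypropyl group on the carbinol carbon (ring centres undefined) | C[C@H](CC1(O)CC(=O)CC(=O)C1C(=O)O[C@H](C)CC(=O)OCc2ccccc2)O[Si](C)(C)C(C)(C)C | intermediate
13 | benzyl (R)-3-[(2,4-dihydroxy-6-{(R)-2-[(tert-butyldimethylsilyl)oxy]propyl}benzoyl)oxy]butanoate | C[C@H](Cc1cc(O)cc(O)c1C(=O)O[C@H](C)CC(=O)OCc2ccccc2)O[Si](C)(C)C(C)(C)C | intermediate
14 | benzyl (R)-3-[(2,4-bis(benzyloxy)-6-{(R)-2-[(tert-butyldimethylsilyl)oxy]propyl}benzoyl)oxy]butanoate | C[C@H](Cc1cc(OCc2ccccc2)cc(OCc2ccccc2)c1C(=O)O[C@H](C)CC(=O)OCc2ccccc2)O[Si](C)(C)C(C)(C)C | intermediate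
15 | benzyl (R)-3-({2,4-bis(benzyloxy)-6-[(R)-2-hydroxypropyl]benzoyl}oxy)butanoate | C[C@H](Cc1cc(OCc2ccccc2)cc(OCc2ccccc2)c1C(=O)O[C@H](C)CC(=O)OCc2ccccc2)O | intermediate
16 | 2,4-dihydroxy-6-methylbenzoic acid (orsellinic acid) | Cc1cc(O)cc(O)c1C(=O)O | starting material
17 | (S)-pent-4-en-2-ol | C[C@H](O)CC=C | starting material
18 | (R)-pent-4-en-2-yl 2,4-dihydroxy-6-methylbenzoate | C=CC[C@@H](C)OC(=O)c1c(O)cc(O)cc1C | intermediate
19 | (R)-pent-4-en-2-yl 2,4-bis(benzyloxy)-6-methylbenzoate | C=CC[C@@H](C)OC(=O)c1c(OCc2ccccc2)cc(OCc2ccccc2)cc1C | intermediate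
20 | benzylic lithium derivative of 19 | [Li+].[CH2-]c1cc(OCc2ccccc2)cc(OCc2ccccc2)c1C(=O)O[C@H](C)CC=C | intermediate
21 | (R)-pent-4-en-2-yl 2,4-bis(benzyloxy)-6-{(R)-4-[(tert-butyldimethylsilyl)oxy]-2-oxopentyl}benzoate | C=CC[C@@H](C)OC(=O)c1c(OCc2ccccc2)cc(OCc2ccccc2)cc1CC(=O)C[C@@H](C)O[Si](C)(C)C(C)(C)C | intermediate
22 | (2R)-4,5-dihydroxypentan-2-yl ester corresponding to 21 (C4 carbinol undefined) | OCC(O)C[C@@H](C)OC(=O)c1c(OCc2ccccc2)cc(OCc2ccccc2)cc1CC(=O)C[C@@H](C)O[Si](C)(C)C(C)(C)C | intermediate
23 | (R)-4-oxobutan-2-yl 2,4-bis(benzyloxy)-6-{(R)-4-[(tert-butyldimethylsilyl)oxy]-2-oxopentyl}benzoate | O=CC[C@@H](C)OC(=O)c1c(OCc2ccccc2)cc(OCc2ccccc2)cc1CC(=O)C[C@@H](C)O[Si](C)(C)C(C)(C)C | intermediate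
24 | (R)-3-[(2,4-bis(benzyloxy)-6-{(R)-4-[(tert-butyldimethylsilyl)oxy]-2-oxopentyl}benzoyl)oxy]butanoic acid | OC(=O)C[C@@H](C)OC(=O)c1c(OCc2ccccc2)cc(OCc2ccccc2)cc1CC(=O)C[C@@H](C)O[Si](C)(C)C(C)(C)C | intermediate
25 | benzyl (R)-3-({2,4-bis(benzyloxy)-6-[(R)-2-({(R)-3-[(2,4-bis(benzyloxy)-6-{(R)-4-[(tert-butyldimethylsilyl)oxy]-2-oxopentyl}benzoyl)oxy]butanoyl}oxy)propyl]benzoyl}oxy)butanoate | C[C@H](Cc1cc(OCc2ccccc2)cc(OCc2ccccc2)c1C(=O)O[C@H](C)CC(=O)OCc2ccccc2)OC(=O)C[C@@H](C)OC(=O)c1c(OCc2ccccc2)cc(OCc2ccccc2)cc1CC(=O)C[C@@H](C)O[Si](C)(C)C(C)(C)C | intermediate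
26 | benzyl (R)-3-({2,4-bis(benzyloxy)-6-[(R)-2-({(R)-3-[(2,4-bis(benzyloxy)-6-[(R)-4-hydroxy-2-oxopentyl]benzoyl)oxy]butanoyl}oxy)propyl]benzoyl}oxy)butanoate | C[C@H](Cc1cc(OCc2ccccc2)cc(OCc2ccccc2)c1C(=O)O[C@H](C)CC(=O)OCc2ccccc2)OC(=O)C[C@@H](C)OC(=O)c1c(OCc2ccccc2)cc(OCc2ccccc2)cc1CC(=O)C[C@@H](C)O | intermediate
27 | hansforester I | C[C@H](Cc1cc(O)cc(O)c1C(=O)O[C@H](C)CC(=O)O)OC(=O)C[C@@H](C)OC(=O)c1c(O)cc(O)cc1CC(=O)C[C@@H](C)O | target

Total step count: 16. Longest linear sequence: 9 steps (2, 3, 4, 6, 7, 8, 14, 15, 16).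

Steps most likely to fail

Step 6. Capture of the acylketene by the electron-poor, weakly nucleophilic hydroxyl of 9 may be slower than internal O-acylation by the enolised 1,3-diketone. β-Elimination of the aroyloxy group may also set in during the amine treatment. The fallback runs from 8 back to 14 and carries the terminal carboxyl as an alkene.
- Heating 8 in toluene with an excess of commercial (R)-pent-4-en-2-ol (C[C@@H](O)CC=C) uses a more nucleophilic alcohol with nothing to eliminate. Through acylketene 10 it should give the pentenyl triketo ester F1.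
- Et3N closes F1 to the aldol adduct F2, and dilute acid dehydrates this to (R)-pent-4-en-2-yl 2,4-dihydroxy-6-{(R)-2-[(tert-butyldimethylsilyl)oxy]propyl}benzoate F3.
- Benzylation (BnBr, K2CO3, DMF) gives the bis(benzyl ether) F4.
- OsO4/NaIO4 cleaves the alkene through the vicinal diol F5 to the aldehyde F6, and NaClO2 oxidation gives the acid F7.
- Alkylation of the carboxylate of F7 (BnBr, KHCO3, DMF) gives 14.

Step 14. Activation of acid 24 acidifies its α-hydrogens, so E1cB loss of the ring B carboxylate may compete with acyl transfer. Alcohol 15 may meanwhile lactonise onto its own aryl ester. The fallback runs from 15 back to 25 and activates the alcohol instead of the acid, through two Mitsunobu inversions.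
- 15 with chloroacetic acid, PPh3 and DIAD gives the inverted (S)-chloroacetate F8.
- Thiourea and NaHCO3 in EtOH remove the chloroacetyl group selectively to give the (S)-alcohol F9.
- A second Mitsunobu reaction of F9 with 24 restores the (R) configuration and gives 25. In this reaction 24 acts only as a carboxylate nucleophile and never becomes an acyl donor.

Step 4. Proton transfer from the α-methylene of amide 6 to the strongly basic dianion, followed by loss of silanolate, may consume the partners before C–C bond formation, as may sluggish acyl transfer. The fallback runs from 6 and 3 back to 8 and replaces acylation by aldol addition and oxidation.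
- iBu2AlH (THF, −78 °C) reduces 6 to (R)-3-[(tert-butyldimethylsilyl)oxy]butanal F10.
- Dianion 7 adds to this far more electrophilic carbonyl at −78 °C to give the β-hydroxy ketone F11 as both carbinol epimers.
- Dess–Martin periodinane in CH2Cl2 at rt oxidises F11 to 8.

Further compounds
F1 | step 6 | (R)-pent-4-en-2-yl (R)-9-[(tert-butyldimethylsilyl)oxy]-3,5,7-trioxodecanoate | C[C@H](CC(=O)CC(=O)CC(=O)CC(=O)O[C@H](C)CC=C)O[Si](C)(C)C(C)(C)C
F2 | step 6 | aldol adduct of F1 (2-hydroxy-4,6-dioxocyclohexanecarboxylate, ring centres undefined) | C[C@H](CC1(O)CC(=O)CC(=O)C1C(=O)O[C@H](C)CC=C)O[Si](C)(C)C(C)(C)C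
F3 | step 6 | (R)-pent-4-en-2-yl 2,4-dihydroxy-6-{(R)-2-[(tert-butyldimethylsilyl)oxy]propyl}benzoate | C=CC[C@@H](C)OC(=O)c1c(O)cc(O)cc1C[C@@H](C)O[Si](C)(C)C(C)(C)C
F4 | step 6 | (R)-pent-4-en-2-yl 2,4-bis(benzyloxy)-6-{(R)-2-[(tert-butyldimethylsilyl)oxy]propyl}benzoate | C=CC[C@@H](C)OC(=O)c1c(OCc2ccccc2)cc(OCc2ccccc2)cc1C[C@@H](C)O[Si](C)(C)C(C)(C)C
F5 | step 6 | (2R)-4,5-dihydroxypentan-2-yl ester corresponding to F4 (C4 carbinol undefined) | OCC(O)C[C@@H](C)OC(=O)c1c(OCc2ccccc2)cc(OCc2ccccc2)cc1C[C@@H](C)O[Si](C)(C)C(C)(C)C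
F6 | step 6 | (R)-4-oxobutan-2-yl 2,4-bis(benzyloxy)-6-{(R)-2-[(tert-butyldimethylsilyl)oxy]propyl}benzoate | O=CC[C@@H](C)OC(=O)c1c(OCc2ccccc2)cc(OCc2ccccc2)cc1C[C@@H](C)O[Si](C)(C)C(C)(C)C
F7 | step 6 | (R)-3-[(2,4-bis(benzyloxy)-6-{(R)-2-[(tert-butyldimethylsilyl)oxy]propyl}benzoyl)oxy]butanoic acid | OC(=O)C[C@@H](C)OC(=O)c1c(OCc2ccccc2)cc(OCc2ccccc2)cc1C[C@@H](C)O[Si](C)(C)C(C)(C)C
F8 | step 14 | benzyl (R)-3-({2,4-bis(benzyloxy)-6-[(S)-2-(2-chloroacetoxy)propyl]benzoyl}oxy)butanoate | C[C@@H](Cc1cc(OCc2ccccc2)cc(OCc2ccccc2)c1C(=O)O[C@H](C)CC(=O)OCc2ccccc2)OC(=O)CCl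
F9 | step 14 | benzyl (R)-3-({2,4-bis(benzyloxy)-6-[(S)-2-hydroxypropyl]benzoyl}oxy)butanoate | C[C@@H](Cc1cc(OCc2ccccc2)cc(OCc2ccccc2)c1C(=O)O[C@H](C)CC(=O)OCc2ccccc2)O
F10 | step 4 | (R)-3-[(tert-butyldimethylsilyl)oxy]butanal | C[C@H](CC=O)O[Si](C)(C)C(C)(C)C
F11 | step 4 | 6-[(6R)-6-(tert-butyldimethylsilyloxy)-4-hydroxy-2-oxoheptyl]-2,2-dimethyl-4H-1,3-dioxin-4-one (C4 carbinol undefined) | C[C@H](CC(O)CC(=O)CC1=CC(=O)OC(C)(C)O1)O[Si](C)(C)C(C)(C)C
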